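**Retrosynthetic overview**

1. The target is a 6-hydroxy-7-methoxycoumarin (coumarin A: O1, C2, C3, C4, C4a to C8a) whose C3 carries an ether oxygen bound to C7 of a second coumarin (coumarin B), which is bought intact as umbelliferone.
2. Feature: O1 of the lactone ring of coumarin A sits on aryl carbon C8a, and C8a is para to the oxygen on C6. Taking O1 out leaves a 1-indanone (C1=O becomes C2, C2 becomes C3, C3 becomes C4, C7a becomes C8a) whose carbonyl-bound aryl carbon is a para-alkoxy-activated migrating group.
3. Disconnections, backwards: O-benzyl at C6; C3–C4 dehydrogenation; O1 insertion by Baeyer–Villiger ring expansion; C3–O ether by SN2 of umbelliferone on a 2-bromoindanone; indanone C1–C7a bond by Friedel–Crafts acylation; side chain by Knoevenagel–Doebner reaction on isovanillin.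
4. Ring order: the benzene ring of A and both rings of B come with the starting materials; the cyclopentanone ring is closed in step 3, expanded to the six-membered lactone in step 7 and aromatized in step 8.

Key step: step 7

Remark on the chemistry: the target has no stereocentre; the sp3 centre present in compounds 8, 10 and 12 is carried as a racemate and removed in step 8.

**Route**

Step 1
Reactants: 1 isovanillin (3-hydroxy-4-methoxybenzaldehyde); 2 malonic acid
Product: 4 (E)-3-(3-hydroxy-4-methoxyphenyl)prop-2-enoic acid (isoferulic acid), via arylidenemalonic acid 3 (not isolated)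
Conditions: pyridine, piperidine (cat.), 90 °C; then aq. HCl
Reagents that add atoms: none
Why: Knoevenagel condensation followed by decarboxylation of the arylidenemalonic acid in hot pyridine (Doebner modification) should give the E-cinnamic acid, the free phenol being tolerated.

Step 2
Reactants: 4 isoferulic acid
Product: 5 3-(3-hydroxy-4-methoxyphenyl)propanoic acid
Conditions: H2 (1 atm), 10% Pd/C, MeOH, rt
Reagents that add atoms: none
Why: Catalytic hydrogenation should saturate the conjugated alkene only, leaving the arene, phenol and acid untouched.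

Step 3
Reactants: 5 3-(3-hydroxy-4-methoxyphenyl)propanoic acid
Product: 6 5-hydroxy-6-methoxy-2,3-dihydro-1H-inden-1-one
Conditions: MeSO3H (neat), 90 °C; then ice water
Reagents that add atoms: none
Why: Intramolecular Friedel–Crafts acylation should close the five-membered ketone at the ring position para to the hydroxyl group, because the other position ortho to the chain is flanked by the chain and the hydroxyl and is only ortho-activated.

Step 4
Reactants: 6 5-hydroxy-6-methoxy-2,3-dihydro-1H-inden-1-one
Product: 7 5-(benzyloxy)-6-methoxy-2,3-dihydro-1H-inden-1-one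
Conditions: BnBr, K2CO3, DMF, rt
Reagents that add atoms: benzyl bromide, BrCc1ccccc1
Why: Williamson ether synthesis on the phenoxide should be clean because K2CO3 does not enolize the indanone to a useful extent.

Step 5
Reactants: 7 5-(benzyloxy)-6-methoxy-2,3-dihydro-1H-inden-1-one
Product: 8 5-(benzyloxy)-2-bromo-6-methoxy-2,3-dihydro-1H-inden-1-one (racemic)
Conditions: CuBr2 (2.1 equiv), EtOAc/CHCl3 (1:1), reflux
Reagents that add atoms: CuBr2, Br[Cu]Br
Why: Bromination of the ketone through its copper-bound enol (King α-bromination with CuBr2) should stop at the α-monobromide and spare the carbonyl-deactivated alkoxyarene and the benzyl ether; the new C2 centre forms as a racemate and needs no control.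

Step 6
Reactants: 8 5-(benzyloxy)-2-bromo-6-methoxy-2,3-dihydro-1H-inden-1-one; 9 umbelliferone (7-hydroxy-2H-chromen-2-one)
Product: 10 5-(benzyloxy)-6-methoxy-2-[(2-oxo-2H-chromen-7-yl)oxy]-2,3-dihydro-1H-inden-1-one (racemic)
Conditions: K2CO3 (1.5 equiv), acetone, 0 °C to rt
Reagents that add atoms: none
Why: Williamson-type SN2 displacement of the carbonyl-activated secondary bromide by the weakly basic umbelliferone phenoxide should give the α-aryloxy ketone; the racemic bromide gives the racemic ether and the lactone of coumarin B survives carbonate in acetone.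

Step 7
Reactants: 10 5-(benzyloxy)-6-methoxy-2-[(2-oxo-2H-chromen-7-yl)oxy]-2,3-dihydro-1H-inden-1-one (racemic)
Product: 12 6-(benzyloxy)-7-methoxy-3-[(2-oxo-2H-chromen-7-yl)oxy]-3,4-dihydro-2H-chromen-2-one (racemic), via Criegee peroxy hemiketal 11 (not isolated)
Conditions: mCPBA (2 equiv), CF3CO2H (1 equiv), CH2Cl2, 0 °C to rt, dark; then aq. Na2S2O3/NaHCO3 wash
Reagents that add atoms: m-chloroperoxybenzoic acid, OOC(=O)c1cccc(Cl)c1
Why: Acid-assisted addition of the peracid to the C1 carbonyl gives the tetrahedral peroxy hemiketal 11, in which the aryl carbon C7a, lying anti to the O–O bond, shifts from C1 to the proximal peroxide oxygen as m-chlorobenzoate leaves. The closest known reactions are the Baeyer–Villiger oxidation of 1-indanones to 3,4-dihydrocoumarins and of p-alkoxyaryl α-aryloxymethyl ketones to aryl esters. The six-membered lactone ring is formed by ring expansion, the oxygen being inserted into the C1–C7a bond of the five-membered ring by a 1,2-shift and not by an end-to-end closure. No stereocentre is created: C2 of the indanone becomes C3 of the lactone unchanged and racemic, and the hemiketal carbon of 11 returns to a carbonyl. The step needs migration of the aryl carbon in preference to the aryloxy-bearing CH; the benzyloxy group para to C7a stabilizes the bridged, phenonium-like transition state, whereas the oxygen on C2 is tied to the electron-poor coumarinyl ring and acts mainly as an inductive acceptor. The electron-poor C3=C4 bond of coumarin B and the benzyl ether should not react with the peracid.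

Step 8
Reactants: 12 6-(benzyloxy)-7-methoxy-3-[(2-oxo-2H-chromen-7-yl)oxy]-3,4-dihydro-2H-chromen-2-one (racemic)
Product: 13 6-(benzyloxy)-7-methoxy-3-[(2-oxo-2H-chromen-7-yl)oxy]-2H-chromen-2-one
Conditions: DDQ (1.5 equiv), 1,4-dioxane, reflux
Reagents that add atoms: none
Why: DDQ dehydrogenation should proceed by hydride abstraction from benzylic C4, whose cation is stabilized through C4a by the para methoxy group on C7, followed by loss of the acidic C3 proton to give the aromatic pyranone, which removes the only stereocentre.

Step 9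
Reactants: 13 6-(benzyloxy)-7-methoxy-3-[(2-oxo-2H-chromen-7-yl)oxy]-2H-chromen-2-one
Product: 14 6-hydroxy-7-methoxy-3-[(2-oxo-2H-chromen-7-yl)oxy]-2H-chromen-2-one (target)
Conditions: BCl3 (1 M in CH2Cl2, 3 equiv), pentamethylbenzene (4 equiv), CH2Cl2, −78 °C; then H2O
Reagents that add atoms: none
Why: Lewis-acid debenzylation with pentamethylbenzene as a non-basic benzyl cation scavenger should cleave only the aryl benzyl ether at −78 °C, leaving the methyl ether, the diaryl-type ether at C3 and both lactones intact and avoiding C-benzylation of the electron-rich ring.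

**Compound list**

1 | isovanillin (3-hydroxy-4-methoxybenzaldehyde) | COc1ccc(C=O)cc1O | starting material
2 | malonic acid | OC(=O)CC(=O)O | starting material
3 | 2-[(3-hydroxy-4-methoxyphenyl)methylidene]propanedioic acid | COc1ccc(C=C(C(=O)O)C(=O)O)cc1O | intermediate
4 | (E)-3-(3-hydroxy-4-methoxyphenyl)prop-2-enoic acid (isoferulic acid) | COc1ccc(/C=C/C(=O)O)cc1O | intermediate
5 | 3-(3-hydroxy-4-methoxyphenyl)propanoic acid | COc1ccc(CCC(=O)O)cc1O | intermediate
6 | 5-hydroxy-6-methoxy-2,3-dihydro-1H-inden-1-one | COc1cc2c(cc1O)CCC2=O | intermediate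
7 | 5-(benzyloxy)-6-methoxy-2,3-dihydro-1H-inden-1-one | COc1cc2c(cc1OCc1ccccc1)CCC2=O | intermediate
8 | 5-(benzyloxy)-2-bromo-6-methoxy-2,3-dihydro-1H-inden-1-one (racemic) | COc1cc2c(cc1OCc1ccccc1)CC(Br)C2=O | intermediate
9 | umbelliferone (7-hydroxy-2H-chromen-2-one) | O=c1ccc2ccc(O)cc2o1 | starting material
10 | 5-(benzyloxy)-6-methoxy-2-[(2-oxo-2H-chromen-7-yl)oxy]-2,3-dihydro-1H-inden-1-one (racemic) | COc1cc2c(cc1OCc1ccccc1)CC(Oc1ccc3ccc(=O)oc3c1)C2=O | intermediate
11 | 5-(benzyloxy)-1-hydroxy-6-methoxy-2-[(2-oxo-2H-chromen-7-yl)oxy]-2,3-dihydro-1H-inden-1-yl 3-chlorobenzenecarboperoxoate (racemic, mixture of diastereomers) | COc1cc2c(cc1OCc1ccccc1)CC(Oc1ccc3ccc(=O)oc3c1)C2(O)OOC(=O)c1cccc(Cl)c1 | intermediate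
12 | 6-(benzyloxy)-7-methoxy-3-[(2-oxo-2H-chromen-7-yl)oxy]-3,4-dihydro-2H-chromen-2-one (racemic) | COc1cc2OC(=O)C(Oc3ccc4ccc(=O)oc4c3)Cc2cc1OCc1ccccc1 | intermediate
13 | 6-(benzyloxy)-7-methoxy-3-[(2-oxo-2H-chromen-7-yl)oxy]-2H-chromen-2-one | COc1cc2oc(=O)c(Oc3ccc4ccc(=O)oc4c3)cc2cc1OCc1ccccc1 | intermediate
14 | 6-hydroxy-7-methoxy-3-[(2-oxo-2H-chromen-7-yl)oxy]-2H-chromen-2-one | COc1cc2oc(=O)c(Oc3ccc4ccc(=O)oc4c3)cc2cc1O | target

**Step count**

Total steps: 9. Longest linear sequence: 9 steps (isovanillin 1 to target 14); umbelliferone 9 enters in step 6.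

**Steps most likely to fail**

Step 7. The aryloxy-bearing sp3 carbon may migrate in place of the aryl carbon, or the electron-rich aryl ketone may add the peracid too slowly, so that the ring-expanded lactone is formed with the wrong connectivity or not at all. The fallback sets out from indanone 7, in which the only competitor of the aryl carbon is a CH2 group. Baeyer–Villiger oxidation of 7 (mCPBA, CF3CO2H, CH2Cl2) should give 6-(benzyloxy)-7-methoxy-3,4-dihydro-2H-chromen-2-one F1. Its lithium enolate (LiN(SiMe3)2, THF, −78 °C) would be hydroxylated with 3-phenyl-2-(phenylsulfonyl)oxaziridine to racemic 6-(benzyloxy)-3-hydroxy-7-methoxy-3,4-dihydro-2H-chromen-2-one F2. Mitsunobu etherification of F2 with umbelliferone 9 (PPh3, diisopropyl azodicarboxylate, THF, 0 °C) then forms the C3–O bond and returns to the route at compound 12.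

Step 8. DDQ may attack the benzylic CH2 of the benzyl ether, or hydride abstraction from C4 may stall next to the electron-withdrawing aryloxy group on C3. The fallback sets out from compound 12 and uses the acidity of C3–H instead of hydride abstraction. Deprotonation (LiN(SiMe3)2, THF, −78 °C) and trapping with PhSeBr should give 6-(benzyloxy)-7-methoxy-3-[(2-oxo-2H-chromen-7-yl)oxy]-3-(phenylselanyl)-3,4-dihydro-2H-chromen-2-one F3. Oxidation with H2O2 (CH2Cl2, 0 °C) gives the selenoxide 6-(benzyloxy)-7-methoxy-3-[(2-oxo-2H-chromen-7-yl)oxy]-3-(phenylseleninyl)-3,4-dihydro-2H-chromen-2-one F4, which is not isolated. It undergoes syn elimination toward C4–H, the only β-hydrogens available, and the route is rejoined at compound 13.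

Step 6. Dehydrobromination of 8 to the indenone and C-alkylation of the enolizable product may compete with O-alkylation of the phenoxide. The fallback sets out from indanone 7 and forms the C2–O bond by carbenoid O–H insertion instead of substitution. Claisen formylation (HCO2Et, NaH, THF) should give 5-(benzyloxy)-2-(hydroxymethylidene)-6-methoxy-2,3-dihydro-1H-inden-1-one F5. Deformylative Regitz diazo transfer (4-methylbenzenesulfonyl azide, Et3N, CH2Cl2) gives 5-(benzyloxy)-2-diazo-6-methoxy-2,3-dihydro-1H-inden-1-one F6. Slow addition of F6 to umbelliferone 9 and Rh2(OAc)4 (1 mol%) in 1,2-dichloroethane at 60 °C should give the α-aryloxy ketone and return to the route at compound 10.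

**Further compounds**

F1 | step 7 | 6-(benzyloxy)-7-methoxy-3,4-dihydro-2H-chromen-2-one | COc1cc2OC(=O)CCc2cc1OCc1ccccc1
F2 | step 7 | 6-(benzyloxy)-3-hydroxy-7-methoxy-3,4-dihydro-2H-chromen-2-one (racemic) | COc1cc2OC(=O)C(O)Cc2cc1OCc1ccccc1
F3 | step 8 | 6-(benzyloxy)-7-methoxy-3-[(2-oxo-2H-chromen-7-yl)oxy]-3-(phenylselanyl)-3,4-dihydro-2H-chromen-2-one (racemic) | COc1cc2OC(=O)C([Se]c3ccccc3)(Oc3ccc4ccc(=O)oc4c3)Cc2cc1OCc1ccccc1
F4 | step 8 | 6-(benzyloxy)-7-methoxy-3-[(2-oxo-2H-chromen-7-yl)oxy]-3-(phenylseleninyl)-3,4-dihydro-2H-chromen-2-one (mixture of diastereomers) | COc1cc2OC(=O)C([Se](=O)c3ccccc3)(Oc3ccc4ccc(=O)oc4c3)Cc2cc1OCc1ccccc1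
F5 | step 6 | 5-(benzyloxy)-2-(hydroxymethylidene)-6-methoxy-2,3-dihydro-1H-inden-1-one | COc1cc2c(cc1OCc1ccccc1)CC(=CO)C2=O
F6 | step 6 | 5-(benzyloxy)-2-diazo-6-methoxy-2,3-dihydro-1H-inden-1-one | COc1cc2c(cc1OCc1ccccc1)CC(=[N+]=[N-])C2=O
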